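(The rate constants are invented; the run is a simulation.)

The ratio of coupling partner to starting material, 0.300 in Wednesday's flask, tells what to watch in a repeat: when the catalyst has turned the coupling partner into target, starting material still stands beside that target, and the two are consumed together in the side reaction.

| setting | Wednesday's | Thursday's | Friday's | Sunday's |
|---|---|---|---|---|
| starting material | 0.10 M | 0.10 M | 0.10 M | 0.10 M |
| coupling partner | 0.0300 M | 0.0600 M | 0.120 M | 0.250 M |
| free catalyst | 1.8 mM | 1.8 mM | 1.8 mM | 1.8 mM |
| time | 6.0 h | 6.0 h | 6.0 h | 6.0 h |

    starting material + free catalyst → catalyst intermediate A (k1 = 0.920 /M/s)
    catalyst intermediate A ⇌ catalyst intermediate B (K2 = 85, k2 = 0.0138 /s)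
    coupling partner + catalyst intermediate B → catalyst intermediate C (k3 = 2.10 /M/s)
    catalyst intermediate C → by-product + catalyst intermediate D (k4 = 0.182 /s)
    catalyst intermediate D → free catalyst + target (k5 = 0.0879 /s)
    starting material + target → side product (k6 = 0.00226 /M/s)
    target + free catalyst ⇌ isomer of the product + free catalyst, rate k7*[free catalyst]*[target] forward; the back reaction follows from the equilibrium constant (K7 = 2.8, k7 = 0.118 /M/s)
    coupling partner + target → over-reaction product (k8 = 6.86 × 10⁻⁴ /M/s)

- percentages count the starting material that a species holds: one side product counts as two
- "hardly changes" means that all values lie within two and a half points (for a concentration: within two and a half percent of the largest)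
- run time (Wednesday's): 6.0 h

- share of target in all that became target or side product or isomer of the product or over-reaction product for Wednesday's, Thursday's, Friday's, Sunday's, in this order
- how that number moves from the first to the last of them (falls all the way / hardly changes / rises all the way / falls, then rises / rises, then falls)

I reckon Wednesday's flask by hand. One turn of the catalyst takes the sum of its forward waits, 116 s. The longest wait is the turning of catalyst intermediate A into catalyst intermediate B, 72.5 s, so I call it the rate-limiting step. At that pace Wednesday's flask has used its 0.0300 M of coupling partner, the limiting reagent, after about 0.537 h, and a tail of 5.46 h follows.

In that tail c(starting material) begins near 0.0700 M. It would end at 0.0400 M if the side reaction took every target, since each side product costs one more starting material. Target is lost in a second-order step, at the side reaction's constant times c(starting material) times c(target), and c(starting material) falls along with it, so each reckoning below is an approximation that holds c(starting material) at a chosen fixed value. I set the isomer of the product and the over-reaction product aside. If a fraction e of the target survives, each lost target counts double as side product, so the share is e/(2 − e).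

From above, holding the lowest c(starting material) through the tail:

share = 9.23 %

From below, holding the highest through the whole run:

share = 1.67 %

To tighten this, I replace the curve by its mean. I take the midpoint, 0.0550 M, and from it the mean loss constant, the side reaction's constant times the mean c(starting material) over the tail, 0.447 /h:

share = 4.54 %

The real curve falls steepest at its start, so its mean sits under the midpoint and more target survives. I therefore commit to a share a little above 4.54 %, and below 9.23 %.

The forecast gives 5 %, 24 %, 15 % and 7.4 %, rises, then falls, on the ground that “Leftover starting material slowly eats target by step 6 over the remaining hours”, and its first figure stands inside my tightened bracket .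

The flasks give 5.10 %, 25.4 %, 15.2 % and 7.34 %, rises, then falls. In Wednesday's flask at 3.00 h, target stands at 8.45 % and starting material at 48.0 %, and at 6.00 h they stand at 2.85 % and 42.4 %. The mean of those two starting-material readings gives a loss constant of 0.367 /h, lower than my 0.447 /h, and it carries the earlier target reading to 2.81 %. In Thursday's flask the charge less twice the partner falls below zero, so I take zero as the floor. The midpoint then gives a mean loss constant of 0.163 /h, a tail of 5.00 h, and a share of 28.4 %, where Thursday's flask gives 25.4 %.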